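**Plan**

- Target 5 is a saturated 31-membered lactone with 30 ring carbons (C1 the carbonyl carbon, C30 the carbon on the ring oxygen) and one ring oxygen; it has no stereocentre.
- Retrosynthesis: reinstate a C15=C16 double bond (4), cut it by ring-closing metathesis to the open diene ester 3, cut the C1–O ester bond to acid 1 and alcohol 2, and trace 2 back to 1.
- Enabling feature: the C15–C16 bond lies at the midpoint of the ring carbons, so the cut leaves two C15 arms (C1–C15 and C30–C16). Nervonic acid has its only double bond at C15, so the acid gives one arm and its alcohol the other.
- Forward: reduce 1 to 2, esterify 1 with 2 (C1–O bond), close the single ring at C15=C16 with loss of both C9 tails as octadec-9-ene, then hydrogenate.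
- Stereochemistry: none to set. The Z olefins of 3 are consumed in the ring closure and the E/Z geometry of 4 is erased by hydrogenation.

Key step: step 3

Remark: the ring olefin of 4 is expected as an E/Z mixture with E predominant; 4 is written as the E isomer, the Z isomer is not separated, and both converge on 5 in step 4.

**Route**

Step 1
Reactants: 1 nervonic acid, (Z)-tetracos-15-enoic acid
Product: 2 nervonyl alcohol, (Z)-tetracos-15-en-1-ol
Conditions: LiAlH4 (1.5 equiv), THF, 0 °C to reflux; then H2O, 15% aq NaOH, H2O
Reagents that add atoms: none
Why: Hydride reduction of a carboxylic acid: LiAlH4 takes the carboxylate to the primary alkoxide, while the isolated Z double bond at C15 is inert to nucleophilic hydride and keeps its position and geometry.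

Step 2
Reactants: 1 nervonic acid, (Z)-tetracos-15-enoic acid; 2 nervonyl alcohol, (Z)-tetracos-15-en-1-ol
Product: 3 (Z)-tetracos-15-en-1-yl (Z)-tetracos-15-enoate
Conditions: DCC (1.1 equiv), DMAP (0.1 equiv), CH2Cl2, 0 °C to rt; filtration from the urea, silica gel
Reagents that add atoms: none
Why: Steglich esterification: the carbodiimide takes up the elements of water and DMAP acts as acyl-transfer catalyst, so the unhindered primary alcohol 2 is acylated by 1 under neutral conditions at room temperature that leave both Z olefins untouched.

Step 3
Reactants: 3 (Z)-tetracos-15-en-1-yl (Z)-tetracos-15-enoate
Product: 4 (E)-triacont-15-en-30-olide, (E)-oxacyclohentriacont-16-en-2-one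
Conditions: second-generation Grubbs catalyst (H2IMes)(PCy3)Cl2Ru=CHPh (5 mol %, two portions), 1,4-benzoquinone (10 mol %), degassed CH2Cl2 (about 1 mM in 3), reflux (40 °C), Ar; then silica gel (hexane elutes octadec-9-ene, hexane/EtOAc elutes 4)
Reagents that add atoms: none
Why: Ring-closing olefin metathesis by the Chauvin mechanism: the ruthenium alkylidene adds to one Z double bond of 3 by [2+2] cycloaddition, cycloreversion of the ruthenacyclobutane expels a nonylidene tail, and the chain-bound alkylidene repeats the sequence on the second double bond of the same molecule to form C15=C16. The closest known reaction type is the macrocyclising metathesis of diene esters built from unsaturated fatty acids and fatty alcohols, where two internal olefins exchange and an internal olefin, not ethylene, is the co-product. The one ring, the 31-membered lactone, closes end to end by joining the two C15 arms under thermodynamic ring–chain equilibrium; it is strain-free, and at about 1 mM the entropy of making two molecules from one favours ring plus octadec-9-ene over oligomers. No stereocentre is created, and the E geometry written for 4 is only the expected thermodynamic preference, which does not matter because step 4 removes the double bond. The step needs cyclisation to win over oligomerisation and needs both double bonds to stay at C15 until they exchange; high dilution secures the first, and the second rests on the exact placement of each olefin at the fifteenth carbon counted from the carbonyl carbon and from the O–CH2 carbon, guarded by 1,4-benzoquinone, which intercepts the ruthenium hydrides that would migrate the double bonds and give ring homologues. Because every olefin is internal, the propagating carbenes are alkyl-substituted alkylidenes and the fragile ruthenium methylidene never forms.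

Step 4
Reactants: 4 (E)-triacont-15-en-30-olide
Product: 5 triacontan-30-olide, oxacyclohentriacontan-2-one
Conditions: H2 (1 atm), 10% Pd/C, EtOAc, rt
Reagents that add atoms: none
Why: Catalytic hydrogenation over Pd/C saturates the unhindered disubstituted ring olefin of either geometry at room temperature, and the lactone, which has no benzylic or allylic C–O bond, is not cleaved, so the olefin geometry of 4 is erased and the achiral target results.

**Compound list**

1 | nervonic acid, (Z)-tetracos-15-enoic acid | CCCCCCCC/C=C\CCCCCCCCCCCCCC(=O)O | starting material
2 | nervonyl alcohol, (Z)-tetracos-15-en-1-ol | CCCCCCCC/C=C\CCCCCCCCCCCCCCO | intermediate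
3 | (Z)-tetracos-15-en-1-yl (Z)-tetracos-15-enoate | CCCCCCCC/C=C\CCCCCCCCCCCCCC(=O)OCCCCCCCCCCCCCC/C=C\CCCCCCCC | intermediate
4 | (E)-triacont-15-en-30-olide, (E)-oxacyclohentriacont-16-en-2-one | O=C1CCCCCCCCCCCCC/C=C/CCCCCCCCCCCCCCO1 | intermediate
5 | triacontan-30-olide, oxacyclohentriacontan-2-one | O=C1CCCCCCCCCCCCCCCCCCCCCCCCCCCCCO1 | target

Total step count: 4
Longest linear sequence: 4 steps (1 → 2 → 3 → 4 → 5)

**Steps most likely to fail**

Step 3. The ring–chain equilibrium may stall because the octadec-9-ene co-product stays in solution and reopens the ring, oligomers may build up, and double-bond migration before exchange may give ring-contracted or ring-expanded lactones that travel with the product. The fallback sets out from 3 and comes back at 4. Both internal olefins of 3 are first cleaved with ethene (about 10 bar) and the first-generation Grubbs catalyst (PCy3)2Cl2Ru=CHPh in CH2Cl2 at 40 °C. This gives the terminal diene hexadec-15-en-1-yl hexadec-15-enoate F1 and dec-1-ene, which is distilled off. F1 is then closed with the second-generation Grubbs catalyst (H2IMes)(PCy3)Cl2Ru=CHPh and 1,4-benzoquinone in refluxing CH2Cl2 at high dilution under an argon sweep. Ethene leaves the solution, so the same C15=C16 bond forms irreversibly and 4 results.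

Step 2. The activated acid may rearrange to an unreactive N-acylurea, and coupling of the two waxy partners may stop short, leaving acid and alcohol that are hard to remove from 3. The fallback sets out from 1 and comes back at 3. Acid 1 is converted with oxalyl chloride and catalytic DMF in CH2Cl2 (0 °C to rt) into (Z)-tetracos-15-enoyl chloride F2. After removal of the volatiles, F2 acylates alcohol 2 in CH2Cl2 with pyridine and catalytic DMAP (0 °C to rt) to give 3.

Step 1. The lithium and aluminium carboxylates of the long-chain acid may precipitate from THF, so that reduction stops early and unreduced acid is carried into the esterification. The fallback sets out from 1 and comes back at 2. Fischer esterification of 1 (MeOH, catalytic H2SO4, reflux) gives methyl (Z)-tetracos-15-enoate F3. F3 stays in solution and is reduced by LiAlH4 in THF at 0 °C to 2.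

**Further compounds**

F1 | step 3 | hexadec-15-en-1-yl hexadec-15-enoate | C=CCCCCCCCCCCCCCC(=O)OCCCCCCCCCCCCCCC=C
F2 | step 2 | (Z)-tetracos-15-enoyl chloride | CCCCCCCC/C=C\CCCCCCCCCCCCCC(=O)Cl
F3 | step 1 | methyl (Z)-tetracos-15-enoate | CCCCCCCC/C=C\CCCCCCCCCCCCCC(=O)OC
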